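## Retrosynthetic overview

1. Target ⇒ 2-allyl-5-methoxy-4-alkylphenol. The last step forms the C–OMe bond at the quaternary ring carbon by catalyst-controlled oxidative methoxylative para-dearomatisation.
2. Free phenol plus C-allyl group ⇒ aryl allyl ether by aromatic Claisen rearrangement. The allyl group first protects the phenol and then ends up in the target.
3. C-1–OAc ⇒ (1S,2S)-alcohol. This is the second C–O disconnection, an invertive Mitsunobu acetoxylation.
4. (1S,2S)-alcohol ⇒ racemic α-aryl ketone (hydrogenation with dynamic kinetic resolution) ⇒ 3',4'-dimethoxypropiophenone + 4-bromo-3-methoxyphenol (Pd α-arylation, then O-allylation).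
5. Rings: none is built. Both six-membered rings are bought as arenes. Ring A (veratryl) stays aromatic and ring B is dearomatised in the last step.

Assumption 1 (locants): C-1 is the O-bearing benzylic chain carbon and C-2 the methyl-bearing one; the target is (1R,2R, ring C-1 R), and C-2 keeps its spatial arrangement from 5 onwards, its descriptor changing from S to R in step 6 only because the CIP priorities change.

Assumption 2 (catalyst): Cat* = C2-symmetric 2,2'-[(2-iodobenzene-1,3-diyl)bis(oxy)]bis[N-(2,4,6-trimethylphenyl)propanamide], SMILES CC(Oc1cccc(OC(C)C(=O)Nc2c(C)cc(C)cc2C)c1I)C(=O)Nc1c(C)cc(C)cc1C, is used as the enantiomer that leaves open the ring face giving the (R)-quaternary centre; either enantiomer is available from the corresponding ethyl lactate.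

## Route

Step 1
Reactants: 1 1-(3,4-dimethoxyphenyl)propan-1-one; 2 4-bromo-3-methoxyphenol
Product: 3 rac-1-(3,4-dimethoxyphenyl)-2-(4-hydroxy-2-methoxyphenyl)propan-1-one
Conditions: Pd(OAc)2 (2 mol%), rac-2-(di-tert-butylphosphino)-1,1'-binaphthyl (4 mol%), NaOtBu (2.6 equiv), toluene, 80 °C
Reagents that add atoms: none
Why: Palladium-catalysed ketone enolate α-arylation (Buchwald–Hartwig–Miura type) works on unprotected bromophenols when extra NaOtBu carries the OH through as phenoxide, the bulky electron-rich monophosphine handles the electron-rich ortho-substituted bromide, a second arylation is blocked sterically, and C-2 is formed racemic on purpose because it stays base-labile for step 3.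

Step 2
Reactants: 3 rac-1-(3,4-dimethoxyphenyl)-2-(4-hydroxy-2-methoxyphenyl)propan-1-one
Product: 4 rac-2-[4-(allyloxy)-2-methoxyphenyl]-1-(3,4-dimethoxyphenyl)propan-1-one
Conditions: allyl bromide (1.2 equiv), K2CO3, acetone, reflux
Reagents that add atoms: allyl bromide (C=CCBr)
Why: In this Williamson ether synthesis K2CO3 deprotonates only the phenol and not the much less acidic α-aryl ketone, so O-allylation is clean and the allyl group protects the phenol until it becomes the C-allyl group of the target.

Step 3
Reactants: 4 rac-2-[4-(allyloxy)-2-methoxyphenyl]-1-(3,4-dimethoxyphenyl)propan-1-one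
Product: 5 (1S,2S)-2-[4-(allyloxy)-2-methoxyphenyl]-1-(3,4-dimethoxyphenyl)propan-1-ol
Conditions: RuCl2[(R)-xylbinap][(R)-daipen] (0.5 mol%), KOtBu (10 mol%), H2 (10 atm), iPrOH, 25 °C
Reagents that add atoms: none
Why: In this Noyori asymmetric hydrogenation under dynamic kinetic resolution the alkoxide racemises C-2 through the enolate faster than reduction, the (R,R)-catalyst delivers hydride to the face that gives 1S and consumes the Felkin–Anh-matched (2S)-ketone much faster, which fixes C-2 for good and C-1 provisionally, and the outer-sphere Ru–H/N–H mechanism leaves the allyl C=C untouched.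

Step 4
Reactants: 5 (1S,2S)-2-[4-(allyloxy)-2-methoxyphenyl]-1-(3,4-dimethoxyphenyl)propan-1-ol
Product: 7 (1R,2S)-2-[4-(allyloxy)-2-methoxyphenyl]-1-(3,4-dimethoxyphenyl)propyl acetate, via oxyphosphonium acetate 6 (not isolated)
Conditions: PPh3 (1.5 equiv), DIAD (1.5 equiv), AcOH (3 equiv), toluene, −20 °C to rt
Reagents that add atoms: acetic acid (CC(=O)O)
Why: The Mitsunobu esterification forms the C-1–O bond by SN2 attack of acetate on 6 with inversion (1S to 1R), and any leakage through the veratryl-stabilised cation converges on the same (1R,2S)-acetate because allylic 1,3-strain puts H-2 in the cation plane and acetate enters anti to the 2-aryl group.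

Step 5
Reactants: 7 (1R,2S)-2-[4-(allyloxy)-2-methoxyphenyl]-1-(3,4-dimethoxyphenyl)propyl acetate
Product: 9 (1R,2S)-2-(5-allyl-4-hydroxy-2-methoxyphenyl)-1-(3,4-dimethoxyphenyl)propyl acetate, via 6-allylcyclohexa-2,4-dienone 8 (not isolated)
Conditions: N,N-diethylaniline, 190 °C, 4 h
Reagents that add atoms: none
Why: The aromatic Claisen rearrangement ([3,3]-sigmatropic shift to 8, then tautomerisation) goes to the ortho carbon para to OMe because the other ortho site is shielded by the methoxy methyl group that the bulky side chain pushes towards it, it unmasks the phenol and installs the C-allyl group in one operation, and the neutral medium is far below ester-pyrolysis temperature so the acetate and both stereocentres survive.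

Step 6
Reactants: 9 (1R,2S)-2-(5-allyl-4-hydroxy-2-methoxyphenyl)-1-(3,4-dimethoxyphenyl)propyl acetate
Product: 11 (1R,2R)-2-[(1R)-5-allyl-1,2-dimethoxy-4-oxocyclohexa-2,5-dien-1-yl]-1-(3,4-dimethoxyphenyl)propyl acetate, via aryloxy(methoxy)iodane 10 (not isolated)
Conditions: Cat* (10 mol%, enantiomer chosen for the ring configuration of 11), mCPBA (1.2 equiv), MeOH/CH2Cl2 1:3, −20 °C
Reagents that add atoms: methanol (CO)
Why: Proposed new method: catalyst-controlled methoxylative para-dearomatisation, in which mCPBA oxidises the C2-symmetric iodoarene to its trivalent iodine form, the lactamide N–H···O hydrogen bonds fold the mesityl arms into a helical pocket, phenol 9 exchanges onto iodine to give 10 with one ring face covered, and methanol attacks the para carbon (activated by the ortho methoxy group) from the open face in an associative SN2'-type displacement of the iodoarene, kept associative by low temperature and a non-ionising co-solvent, so that the C–O bond and the (R)-quaternary centre form under catalyst rather than substrate control; the closest known reaction types are the chiral aryl iodide catalysed hydroxylative para-dearomatisation of 4-alkylphenols to para-quinols (water as nucleophile, no neighbouring stereocentre) and the achiral PhI(OAc)2/MeOH oxidation of 4-alkylphenols, whereas methanol as external nucleophile on a phenol with a branched stereogenic para substituent has not been shown.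

## Compound list

1 | 1-(3,4-dimethoxyphenyl)propan-1-one | CCC(=O)c1ccc(OC)c(OC)c1 | starting material
2 | 4-bromo-3-methoxyphenol | COc1cc(O)ccc1Br | starting material
3 | rac-1-(3,4-dimethoxyphenyl)-2-(4-hydroxy-2-methoxyphenyl)propan-1-one | CC(C(=O)c1ccc(OC)c(OC)c1)c1ccc(O)cc1OC | intermediate
4 | rac-2-[4-(allyloxy)-2-methoxyphenyl]-1-(3,4-dimethoxyphenyl)propan-1-one | CC(C(=O)c1ccc(OC)c(OC)c1)c1ccc(OCC=C)cc1OC | intermediate
5 | (1S,2S)-2-[4-(allyloxy)-2-methoxyphenyl]-1-(3,4-dimethoxyphenyl)propan-1-ol | C=CCOc1ccc([C@H](C)[C@H](O)c2ccc(OC)c(OC)c2)c(OC)c1 | intermediate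
6 | (1S,2S)-alkoxytriphenylphosphonium acetate of 5 (not isolated) | C=CCOc1ccc([C@H](C)[C@H](O[P+](c2ccccc2)(c2ccccc2)c2ccccc2)c2ccc(OC)c(OC)c2)c(OC)c1.CC(=O)[O-] | intermediate
7 | (1R,2S)-2-[4-(allyloxy)-2-methoxyphenyl]-1-(3,4-dimethoxyphenyl)propyl acetate | C=CCOc1ccc([C@H](C)[C@@H](OC(C)=O)c2ccc(OC)c(OC)c2)c(OC)c1 | intermediate
8 | (1R,2S)-2-(5-allyl-2-methoxy-4-oxocyclohexa-1,5-dien-1-yl)-1-(3,4-dimethoxyphenyl)propyl acetate, the ortho-dienone, mixture at the ring sp3 carbon (not isolated) | C=CCC1C=C([C@H](C)[C@@H](OC(C)=O)c2ccc(OC)c(OC)c2)C(OC)=CC1=O | intermediate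
9 | (1R,2S)-2-(5-allyl-4-hydroxy-2-methoxyphenyl)-1-(3,4-dimethoxyphenyl)propyl acetate | C=CCc1cc([C@H](C)[C@@H](OC(C)=O)c2ccc(OC)c(OC)c2)c(OC)cc1O | intermediate
10 | aryloxy(methoxy)iodane from 9 and oxidised Cat*, trivalent iodine (not isolated; the SMILES here and in Assumption 2 omit the configuration of Cat*) | C=CCc1cc([C@H](C)[C@@H](OC(C)=O)c2ccc(OC)c(OC)c2)c(OC)cc1OI(OC)c1c(OC(C)C(=O)Nc2c(C)cc(C)cc2C)cccc1OC(C)C(=O)Nc1c(C)cc(C)cc1C | intermediate
11 | (1R,2R)-2-[(1R)-5-allyl-1,2-dimethoxy-4-oxocyclohexa-2,5-dien-1-yl]-1-(3,4-dimethoxyphenyl)propyl acetate (CNP0159267.1) | C=CCC1=C[C@@](OC)([C@H](C)[C@@H](OC(C)=O)c2ccc(OC)c(OC)c2)C(OC)=CC1=O | target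

## Step count and risks

Total step count: 6. Longest linear sequence: 6.

**1) Step 6 (the proposed new step).**
- The side chain has its own facial bias. With H-2 lying in the ring plane next to the ortho OMe, sterics favour attack anti to C-1, which gives the wrong epimer, so the catalyst must override it.
- Hydrogen bonding of incoming methanol to the acetate carbonyl on the C-1 face may help the desired attack.
- Para-quinone methide formation at C-2 and slow epoxidation of the allyl group are side paths.
- Fallback (known chemistry, substrate oxidation with separation and recycling instead of catalyst control): it sets out from 9. Oxidation with PhI(OAc)2 (1.1 equiv) in MeOH at 0 °C gives 11 together with the (1S)-configured dienone epimer F1. The two are separated by chromatography. F1 is returned to 9 by reductive rearomatisation with Zn in AcOH, with loss of methanol, and is oxidised again. The fallback comes back to the route at 11.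

**2) Step 4.**
- The hindered, electron-rich benzylic centre may eliminate to the α-methylstilbene.
- It may react with retention through participation of the 2-aryl group.
- It may be trapped by the ortho-methoxy oxygen to give a dihydrobenzofuran.
- Fallback (no substitution at C-1 at all): it sets out from 4 and replaces steps 3 and 4. Racemic 4 is reduced to full conversion under non-racemising, reagent-controlled transfer hydrogenation with RuCl(p-cymene)[(R,R)-TsDPEN] in HCO2H/Et3N 5:2 at 25 °C. This gives the (1R,2S)-alcohol F2 and the (1R,2R)-alcohol F3 in about equal amounts, separable on silica. F2 is acetylated with retention (Ac2O, pyridine, DMAP) and comes back to the route at 7.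

**3) Step 3.**
- Racemisation of the ortho-substituted α-aryl ketone may not outrun hydrogenation, which would erode dr and ee.
- Fallback (diastereoselective reduction followed by resolution instead of dynamic kinetic resolution): it sets out from 4. Felkin–Anh reduction with Li[HB(sec-Bu)3] in THF at −78 °C gives the racemic (1S*,2S*)-alcohol F4.
- Acylative kinetic resolution uses (R)-benzotetramisole (5 mol%, the enantiomer that acylates (R)-1-arylalkanols), isobutyric anhydride (0.6 equiv) and iPr2NEt in CHCl3 at 0 °C. It converts the unwanted enantiomer into the (1R,2R)-isobutyrate F5 and leaves the (1S,2S)-alcohol. The fallback comes back to the route at 5.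

## Further compounds

F1 | step 6 | (1R,2R)-2-[(1S)-5-allyl-1,2-dimethoxy-4-oxocyclohexa-2,5-dien-1-yl]-1-(3,4-dimethoxyphenyl)propyl acetate | C=CCC1=C[C@](OC)([C@H](C)[C@@H](OC(C)=O)c2ccc(OC)c(OC)c2)C(OC)=CC1=O
F2 | step 4 | (1R,2S)-2-[4-(allyloxy)-2-methoxyphenyl]-1-(3,4-dimethoxyphenyl)propan-1-ol | C=CCOc1ccc([C@H](C)[C@@H](O)c2ccc(OC)c(OC)c2)c(OC)c1
F3 | step 4 | (1R,2R)-2-[4-(allyloxy)-2-methoxyphenyl]-1-(3,4-dimethoxyphenyl)propan-1-ol | C=CCOc1ccc([C@@H](C)[C@@H](O)c2ccc(OC)c(OC)c2)c(OC)c1
F4 | step 3 | racemic (1S*,2S*)-2-[4-(allyloxy)-2-methoxyphenyl]-1-(3,4-dimethoxyphenyl)propan-1-ol (both enantiomers) | C=CCOc1ccc([C@H](C)[C@H](O)c2ccc(OC)c(OC)c2)c(OC)c1.C=CCOc1ccc([C@@H](C)[C@@H](O)c2ccc(OC)c(OC)c2)c(OC)c1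
F5 | step 3 | (1R,2R)-2-[4-(allyloxy)-2-methoxyphenyl]-1-(3,4-dimethoxyphenyl)propyl 2-methylpropanoate | C=CCOc1ccc([C@@H](C)[C@@H](OC(=O)C(C)C)c2ccc(OC)c(OC)c2)c(OC)c1
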